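Atoms are numbered from the lactone carbonyl C1 round the ten-membered ring to C9, the propyl-bearing carbon. Everything rests on cutting the alkyl C9–O bond of the lactone. The ring oxygen on C9, the free OH on C8 and the free allylic OH on C7 form an all-erythro triad, the imprint of a trans-2,3-epoxy alcohol opened at its distal carbon. The precursor is therefore an acyclic 7-hydroxy-8,9-epoxy acid that already carries the protected muconate on O2. Ti(OiPr)4 chelates O7 and the oxirane oxygen, and the C1 carboxylate attacks C9 with inversion: one strain-releasing isomerisation closes the ring, sets C9 and unveils the 7,8-diol without protecting groups.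

Key step: step 7

Remark: compounds 1, 3, 4, 8 and 9 are taken as purchasable. The propyl carbons are C10–C12. The target is (2S,7R,8R,9S) in this numbering.

Step 1
Reactants: 1 L-homoallylglycine [(S)-2-aminohex-5-enoic acid]
Product: 2 (S)-2-hydroxyhex-5-enoic acid
Conditions: NaNO2, 1 M aq. H2SO4, 0 °C to rt
Reagents that add atoms: water, O
Why: Diazotisation of an α-amino acid goes with net retention by double inversion through carboxylate participation, so the (S) centre of the chiral-pool amino acid becomes C2 of the target and the remote terminal alkene takes no part.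

Step 2
Reactants: 3 (E)-3-iodoacrylic acid; 4 tert-butyl acrylate
Product: 5 (2E,4E)-6-tert-butoxy-6-oxohexa-2,4-dienoic acid (mono-tert-butyl trans,trans-muconate)
Conditions: Pd(OAc)2 (5 mol %), P(o-tol)3, Et3N, MeCN, 60 °C
Reagents that add atoms: none
Why: Heck reaction, in which oxidative addition of zerovalent palladium into the C–I bond keeps the E geometry and syn insertion followed by syn β-hydride elimination gives the second E alkene, so the two ends of the muconate are differentiated from the outset.

Step 3
Reactants: 5 mono-tert-butyl trans,trans-muconate; 2 (S)-2-hydroxyhex-5-enoic acid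
Product: 7 (S)-2-{[(2E,4E)-6-tert-butoxy-6-oxohexa-2,4-dienoyl]oxy}hex-5-enoic acid (fragment 1), via acid chloride 6 (not isolated)
Conditions: 5, Ghosez reagent, CH2Cl2, 0 °C; then 2, pyridine, 0 °C to rt; aq. NaHCO3, then citric acid
Reagents that add atoms: 1-chloro-N,N,2-trimethylprop-1-en-1-amine (Ghosez reagent), CC(C)=C(Cl)N(C)C (its chlorine stands in 6 only)
Why: Neutral acid chloride formation spares the tert-butyl ester, and Einhorn-type O-acylation of the secondary hydroxyl in pyridine does not touch the C2–H bond, so C2 should stay (S), while any mixed anhydride at C1 is hydrolysed in the bicarbonate work-up.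

Step 4
Reactants: 8 (E)-hex-2-enal; 9 vinylmagnesium bromide
Product: 10 racemic (E)-octa-1,4-dien-3-ol
Conditions: THF, −78 to 0 °C; aqueous work-up
Reagents that add atoms: none
Why: 1,2-Addition of a Grignard reagent to an enal gives the bis-allylic alcohol, whose carbinol centre is left racemic on purpose because the next step resolves it.

Step 5
Reactants: 10 racemic (E)-octa-1,4-dien-3-ol
Product: 11 (1R)-1-[(2R,3R)-3-propyloxiran-2-yl]prop-2-en-1-ol (fragment 2; 7R,8R,9R in target numbering)
Conditions: Ti(OiPr)4 (10 mol %), D-(−)-diisopropyl tartrate (12 mol %), tBuOOH (0.45 equiv), 4 Å MS, CH2Cl2, −20 °C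
Reagents that add atoms: tert-butyl hydroperoxide, CC(C)(C)OO
Why: Sharpless kinetic resolution, in which the D-(−)-tartrate catalyst takes the (R)-alcohol as the fast enantiomer and epoxidises its more nucleophilic E-disubstituted alkene on the face that gives the erythro trans-epoxy alcohol, setting C7, C8 and C9 at once, while the (S)-alcohol, whose only matched alkene is the sluggish vinyl group, stays behind.

Step 6
Reactants: 7 fragment 1; 11 fragment 2
Product: 12 (2S,5E,7R)-2-{[(2E,4E)-6-tert-butoxy-6-oxohexa-2,4-dienoyl]oxy}-7-hydroxy-7-[(2R,3R)-3-propyloxiran-2-yl]hept-5-enoic acid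
Conditions: second-generation Hoveyda–Grubbs catalyst RuCl2(H2IMes)(=CH-C6H4-2-OiPr) (5 mol %), 11 (2 equiv), CH2Cl2, 40 °C
Reagents that add atoms: none
Why: Olefin cross metathesis pairs a rapidly homodimerising terminal alkene with a slowly homodimerising secondary allylic alcohol, which favours the cross product and its E alkene under thermodynamic control, while the electron-poor 1,2-disubstituted muconate alkenes, the epoxide and the free acid are tolerated and no stereocentre is touched.

Step 7
Reactants: 12 epoxy hydroxy acid
Product: 13 tert-butyl ester of the target: (2S,5E,7R,8R,9S)-7,8-dihydroxy-9-propylnon-5-en-9-olide acylated on O2 by mono-tert-butyl (2E,4E)-muconate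
Conditions: Ti(OiPr)4 (1.5 equiv), CH2Cl2 (1 mM), slow addition of 12, reflux; aqueous work-up
Reagents that add atoms: none
Why: Ligand exchange places the C7 alkoxide and the C1 carboxylate on tetravalent titanium, the oxirane oxygen completes a five-membered O7–C7–C8–O chelate that polarises the epoxide, and the carboxylate oxygen attacks C9 anti to the breaking C9–O bond in an SN2 opening driven by release of the oxirane strain. The closest known reaction type is the Ti(OiPr)4-mediated C3-selective opening of 2,3-epoxy alcohols by carboxylic acids, which is also known in its intramolecular form as an epoxy-acid macrolactonisation of larger rings. The ten-membered ring closes in a formal 10-endo-tet mode, because both oxirane carbons become ring members and the oxirane oxygen ends as the exocyclic OH on C8. C9 is the only centre that changes, clean inversion turning (9R) of the trans-epoxide into (9S), whereas C7 and C8 keep their C–O bonds and C2 is remote, so the erythro,erythro triad is dictated by the substrate alone. The step needs attack at C9 rather than C8 (ten- against nine-membered lactone), which the chelate secures by weakening the distal C–O bond and the C7 oxygen by deactivating C8 inductively, and it needs cyclisation rather than oligomerisation, which slow addition at high dilution secures. The second carboxyl group is masked as its tert-butyl ester, so only one carboxylate can act as nucleophile.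

Step 8
Reactants: 13 tert-butyl ester of the target
Product: 14 target, (2E,4E)-6-{[(3S,6E,8R,9R,10S)-8,9-dihydroxy-2-oxo-10-propyl-3,4,5,8,9,10-hexahydro-2H-oxecin-3-yl]oxy}-6-oxohexa-2,4-dienoic acid
Conditions: TFA/CH2Cl2 (1:4), 0 °C
Reagents that add atoms: none
Why: Acidolysis of a tert-butyl ester by alkyl–oxygen cleavage (loss of the tert-butyl cation as isobutene) should leave the lactone, the dienoate ester and all four stereocentres untouched, since the C7 allylic alcohol is deactivated towards ionisation by the neighbouring C8 oxygen.

Compound list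
1 | L-homoallylglycine, (S)-2-aminohex-5-enoic acid | C=CCC[C@H](N)C(=O)O | starting material
2 | (S)-2-hydroxyhex-5-enoic acid | C=CCC[C@H](O)C(=O)O | intermediate
3 | (E)-3-iodoacrylic acid | OC(=O)/C=C/I | starting material
4 | tert-butyl acrylate | C=CC(=O)OC(C)(C)C | starting material
5 | (2E,4E)-6-tert-butoxy-6-oxohexa-2,4-dienoic acid | CC(C)(C)OC(=O)/C=C/C=C/C(=O)O | intermediate
6 | tert-butyl (2E,4E)-6-chloro-6-oxohexa-2,4-dienoate (not isolated) | CC(C)(C)OC(=O)/C=C/C=C/C(=O)Cl | intermediate
7 | (S)-2-{[(2E,4E)-6-tert-butoxy-6-oxohexa-2,4-dienoyl]oxy}hex-5-enoic acid | C=CCC[C@H](OC(=O)/C=C/C=C/C(=O)OC(C)(C)C)C(=O)O | intermediate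
8 | (E)-hex-2-enal | CCC/C=C/C=O | starting material
9 | vinylmagnesium bromide | C=C[Mg]Br | starting material
10 | racemic (E)-octa-1,4-dien-3-ol | C=CC(O)/C=C/CCC | intermediate
11 | (1R)-1-[(2R,3R)-3-propyloxiran-2-yl]prop-2-en-1-ol | C=C[C@@H](O)[C@H]1O[C@@H]1CCC | intermediate
12 | (2S,5E,7R)-2-{[(2E,4E)-6-tert-butoxy-6-oxohexa-2,4-dienoyl]oxy}-7-hydroxy-7-[(2R,3R)-3-propyloxiran-2-yl]hept-5-enoic acid | OC(=O)[C@@H](OC(=O)/C=C/C=C/C(=O)OC(C)(C)C)CC/C=C/[C@@H](O)[C@H]1O[C@@H]1CCC | intermediate
13 | tert-butyl ester of the target, (2S,5E,7R,8R,9S)-lactone | CCC[C@@H]1OC(=O)[C@@H](OC(=O)/C=C/C=C/C(=O)OC(C)(C)C)CC/C=C/[C@@H](O)[C@H]1O | intermediate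
14 | target CNP0476488.2 | CCC[C@@H]1OC(=O)[C@@H](OC(=O)/C=C/C=C/C(=O)O)CC/C=C/[C@@H](O)[C@H]1O | target

Total step count: 8. Longest linear sequence: 5 steps (steps 4, 5, 6, 7, 8; the branches from 1 and from 3/4 are equally long).

Steps most likely to fail

Step 7. Oligomerisation may outrun the transannularly strained ten-membered closure, and transfer of isopropoxide from titanium to C9 or to the O2 ester may consume the substrate. The fallback sets out from 7 and 11 and comes back to the route at 14. The same titanium-directed, C9-selective opening is run between two molecules (7, 11, Ti(OiPr)4, CH2Cl2, rt) and should give the open-chain C9 ester diene F1. 2,2-Dimethoxypropane and PPTS convert its 7,8-diol into the cis-dioxolane diene F2. Ring-closing metathesis at C5=C6 with the first-generation Grubbs catalyst RuCl2(=CHPh)(PCy3)2 in dilute refluxing CH2Cl2 should give the (E)-lactone acetonide F3 under kinetic control. Aqueous TFA then removes the acetonide and the tert-butyl ester together and delivers 14. The C9–O bond is still made by epoxide opening with inversion; only the ring closure moves to the alkene.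

Step 6. Ruthenium hydride species may isomerise the free allylic alcohol of 11 to a ketone, and homodimerisation of 7 may stall the exchange. The fallback sets out from 11 and 7 and comes back at 12. Dess–Martin periodinane oxidises 11 to the vinyl epoxy ketone F4, an electron-poor partner that cannot isomerise and that couples E-selectively with terminal alkenes. Metathesis with 7 under the conditions of step 6 should give the enone acid F5. Luche reduction (NaBH4, CeCl3·7H2O, MeOH, −78 °C) of the metal-chelated α,β-epoxy ketone should restore the erythro (7R) alcohol and thus 12.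

Step 3. The carboxyl group of 2 may compete with its hydroxyl group for the acid chloride, which leads through mixed anhydrides to oligoesters of 2, and the pyridinium chloride formed may erode the tert-butyl ester. The fallback sets out from 2 and 5 and comes back at 7. Alkylation of 2 with allyl bromide and Cs2CO3 in DMF gives the allyl hydroxy ester F6. Steglich esterification with 5 (EDC·HCl, DMAP, CH2Cl2) gives the allyl tert-butyl triester F7. Tsuji–Trost deallylation with Pd(PPh3)4 and N-methylaniline in THF frees the C1 acid 7.

Further compounds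
F1 | step 7 | (4S,5R,6R)-5,6-dihydroxyoct-7-en-4-yl (S)-2-{[(2E,4E)-6-tert-butoxy-6-oxohexa-2,4-dienoyl]oxy}hex-5-enoate | CCC[C@H](OC(=O)[C@@H](OC(=O)/C=C/C=C/C(=O)OC(C)(C)C)CCC=C)[C@H](O)[C@H](O)C=C
F2 | step 7 | 7,8-O-isopropylidene derivative of F1 (cis-dioxolane) | CCC[C@H](OC(=O)[C@@H](OC(=O)/C=C/C=C/C(=O)OC(C)(C)C)CCC=C)[C@@H]1OC(C)(C)O[C@@H]1C=C
F3 | step 7 | 7,8-O-isopropylidene derivative of 13 | CCC[C@@H]1OC(=O)[C@@H](OC(=O)/C=C/C=C/C(=O)OC(C)(C)C)CC/C=C/[C@H]2OC(C)(C)O[C@@H]12
F4 | step 6 | 1-[(2S,3R)-3-propyloxiran-2-yl]prop-2-en-1-one | C=CC(=O)[C@H]1O[C@@H]1CCC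
F5 | step 6 | (2S,5E)-2-{[(2E,4E)-6-tert-butoxy-6-oxohexa-2,4-dienoyl]oxy}-7-oxo-7-[(2S,3R)-3-propyloxiran-2-yl]hept-5-enoic acid | OC(=O)[C@@H](OC(=O)/C=C/C=C/C(=O)OC(C)(C)C)CC/C=C/C(=O)[C@H]1O[C@@H]1CCC
F6 | step 3 | allyl (S)-2-hydroxyhex-5-enoate | C=CCC[C@H](O)C(=O)OCC=C
F7 | step 3 | allyl (S)-2-{[(2E,4E)-6-tert-butoxy-6-oxohexa-2,4-dienoyl]oxy}hex-5-enoate | C=CCC[C@H](OC(=O)/C=C/C=C/C(=O)OC(C)(C)C)C(=O)OCC=C
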